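**Retrosynthetic overview**

1. Ring E (thiazine dioxide) is cut last, at its C–S and C–N bonds, to hypotaurine and a naphthoquinone; the quinone (ring D) comes from a 1,4-dimethoxynaphthalene by oxidative demethylation.
2. Ring A: the vinylic methyl group goes back to a ring ketone (enol triflate, Negishi coupling). Ring B (seven-membered enol lactone): the O–C(=O) bond goes back to an aryl bromide, CO and a hydroxymethylene enol.
3. Key disconnection: the aryl–C(quaternary) bond and the bond from the ring A carbon to the enol CH–O carbon are cut together. This gives a 3-bromo-2-naphthyl donor, 3-methylcyclohex-2-enone and a formate ester (asymmetric conjugate arylation with C-formylation of the resulting enolate).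
4. Enabling feature: the ring A carbon that bears the vinylic methyl group is a latent ketone carbon. At the ketone level the quaternary carbon is the β-carbon and the ring carbon carrying the exocyclic =CH–O is the α-carbon of a cyclohexenone, so an aryl nucleophile and a formyl electrophile can be added across one C=C. The formyl group then lands on the hindered α-carbon that deprotonation of the ketone could not reach.
5. Ring order: rings C/D (aryne–furan Diels–Alder, symmetric 6,7-dibromide) → preformed ring A joined in the key step → ring B (carbonylative lactonisation) → ring D to the quinone → ring E.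

Key step: step 3

Assumption: rhodium/(R)-BINAP is taken to deliver aryl groups to 3-methylcyclohex-2-enone with the same facial sense as to cyclohex-2-enone; if the opposite sense is found, (S)-BINAP is used instead.

**Route**

Step 1
Reactants: 1 1,2,4,5-tetrabromobenzene; 2 2-methoxyfuran
Product: 6 6,7-dibromo-4-methoxynaphthalen-1-ol, via aryllithium 3 (not isolated), via 4,5-dibromobenzyne 4 (not isolated), via oxabicyclic cycloadduct 5 (not isolated)
Conditions: n-BuLi (1.0 equiv, slow addition), 2 (3 equiv), toluene, –78 °C → rt; then 1 M HCl
Reagents that add atoms: none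
Why: Bromine–lithium exchange and loss of LiBr generate the symmetric aryne, whose Diels–Alder cycloaddition with the electron-rich furan gives a bridgehead-ketal oxanorbornadiene that opens and aromatises on acid work-up to the 4-methoxynaphthol (aryne–furan cycloaddition/ring opening); no stereocentre survives and the symmetry of the aryne removes any regiochemical question.

Step 2
Reactants: 6 6,7-dibromo-4-methoxynaphthalen-1-ol
Product: 7 6,7-dibromo-1,4-dimethoxynaphthalene
Conditions: MeI, K2CO3, acetone, reflux, N2
Reagents that add atoms: iodomethane, CI
Why: Williamson O-methylation of the naphthol, run at once under inert gas because the electron-rich naphthol is air-sensitive, should give the C2v-symmetric dibromide in which both bromines are equivalent.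

Step 3
Reactants: 7 6,7-dibromo-1,4-dimethoxynaphthalene; 8 3-methylcyclohex-2-en-1-one; 9 2,2,2-trifluoroethyl formate
Product: 14 (R,Z)-3-(3-bromo-5,8-dimethoxynaphthalen-2-yl)-2-(hydroxymethylene)-3-methylcyclohexan-1-one, via aryllithium 10 (not isolated), via arylalane 11 (not isolated), via aluminium enolate 12 (not isolated), via lithium aluminate enolate 13 (not isolated)
Conditions: n-BuLi (1.0 equiv), THF/Et2O, –100 °C; Me2AlCl, –100 → 0 °C; 8 (0.7 equiv), [Rh(cod)Cl]2 (3 mol %), (R)-BINAP (7 mol %), THF, 50 °C; then MeLi, –78 °C; 9 (excess), –78 → 0 °C; 1 M HCl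
Reagents that add atoms: none
Why: Bromine–lithium exchange on the symmetric dibromide and transmetallation give arylalane 11; its aryl group passes to rhodium, the aryl–rhodium species inserts the enone C=C to form the aryl–C(quaternary) bond, and the oxa-π-allyl rhodium is transmetallated to the regiodefined aluminium enolate 12, which after activation as aluminate 13 attacks the formate carbon to form the C–CH(O) bond at the carbon between the carbonyl and the new quaternary centre. The closest known reaction type is the rhodium/BINAP-catalysed asymmetric 1,4-addition of aryl(dimethyl)alanes to 3-methylcyclohex-2-enone, coupled to enolate trapping by Claisen-type C-formylation with 2,2,2-trifluoroethyl formate (tandem conjugate addition–enolate acylation). No ring is closed: this is an intermolecular three-component coupling that joins ring C, the preformed ring A and the future enol carbon of ring B. The only stereocentre, the quaternary carbon, is set by the catalyst: (R)-BINAP is expected to direct the aryl group to the Re face of C3 of the enone, which corresponds to (R) in 14 and to (S) in the target. The step needs aryl rather than methyl transfer from aluminium (sp2 groups transmetallate faster), mono-metallation (one equivalent of n-BuLi at –100 °C, where the ortho-bromoaryllithium should not yet lose LiBr) and formylation at the hindered α-carbon; the last is secured because the enolate is generated only there and any O-formyl material is itself a formyl donor that funnels to the chelated hydroxymethylene ketone.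

Step 4
Reactants: 14 (R,Z)-3-(3-bromo-5,8-dimethoxynaphthalen-2-yl)-2-(hydroxymethylene)-3-methylcyclohexan-1-one
Product: 15 (S)-keto enol lactone (ring B closed; ring A still a cyclohexanone)
Conditions: CO (1 atm), Pd(OAc)2 (5 mol %), Xantphos (6 mol %), Na2CO3, toluene, 90 °C
Reagents that add atoms: carbon monoxide, [C-]#[O+]
Why: Oxidative addition of zerovalent palladium into the aryl C–Br bond, CO insertion and capture of the acylpalladium by the enolate oxygen (carbonylative lactonisation with an internal enol nucleophile) should close ring B by a 7-membered O-acylation at the formyl oxygen, because acylation at the ketone oxygen would give a bridgehead alkene and C-acylation would place a second quaternary carbon next to the first.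

Step 5
Reactants: 15 (S)-keto enol lactone
Product: 17 (S)-dienyl triflate (enol triflate of the ring A ketone), via potassium dienolate 16 (not isolated)
Conditions: KN(SiMe3)2, THF, –78 °C; N-(5-chloropyridin-2-yl)triflimide, –78 → 0 °C; aq. NH4Cl
Reagents that add atoms: N-(5-chloropyridin-2-yl)-1,1,1-trifluoro-N-[(trifluoromethyl)sulfonyl]methanesulfonamide, FC(F)(F)S(=O)(=O)N(c1ccc(Cl)cn1)S(=O)(=O)C(F)(F)F
Why: Deprotonation can occur only at the ring CH2 next to the ketone (the other α-carbon is the fully substituted enol-ester carbon), and O-sulfonylation of the potassium dienolate with the N-aryl triflimide should give a single enol triflate (enol triflate formation).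

Step 6
Reactants: 17 (S)-dienyl triflate
Product: 18 (S)-dimethoxy diene lactone (ring A as in the target; ring D as 1,4-dimethoxyarene)
Conditions: MeZnCl, Pd(PPh3)4 (5 mol %), THF, 0 °C → rt
Reagents that add atoms: methylzinc chloride, C[Zn]Cl
Why: Negishi cross-coupling of the alkenyl triflate with the mild methylzinc reagent installs the vinylic methyl group of ring A and should leave the enol lactone and the aryl ethers untouched.

Step 7
Reactants: 18 (S)-dimethoxy diene lactone
Product: 19 (S)-naphthoquinone lactone (ring D quinone with two free CH positions)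
Conditions: (NH4)2Ce(NO3)6 (2.5 equiv), MeCN/H2O, 0 °C
Reagents that add atoms: water, O
Why: Oxidative demethylation of the 1,4-dimethoxyarene by tetravalent cerium (ipso attack of water on the radical cation and loss of methanol) is expected to be much faster than oxidation of the isolated dienol ester and gives the naphthoquinone.

Step 8
Reactants: 19 (S)-naphthoquinone lactone; 20 hypotaurine (2-aminoethanesulfinic acid)
Product: 24 target compound, via sulfonylhydroquinone 21 (not isolated), via sulfonylquinone 22 (not isolated), via thiazine-fused hydroquinone 23 (not isolated)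
Conditions: 20 (1.3 equiv), MeCN/EtOH/H2O, air, rt, no added base
Reagents that add atoms: none
Why: Biomimetic thiazine annulation in which the sulfinate of zwitterionic hypotaurine adds in conjugate fashion to the quinone CH that is β to the more electrophilic carbonyl (the one para to the lactone carbonyl on ring C), air reoxidises the adduct to the sulfonylquinone, the tethered amine closes ring E by 6-endo aza-Michael addition and a second air oxidation gives the aminoquinone, while the ammonium form of the reagent should protect the enol lactone from aminolysis.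

**Compound list**

1 | 1,2,4,5-tetrabromobenzene | Brc1cc(Br)c(Br)cc1Br | starting material
2 | 2-methoxyfuran | COc1ccco1 | starting material
3 | (2,4,5-tribromophenyl)lithium | [Li]c1cc(Br)c(Br)cc1Br | intermediate (not isolated)
4 | 4,5-dibromobenzyne (4,5-dibromo-1,2-didehydrobenzene) | BrC1=CC#CC=C1Br | intermediate (not isolated)
5 | racemic 6,7-dibromo-1-methoxy-1,4-dihydro-1,4-epoxynaphthalene | COC12C=CC(O1)c1cc(Br)c(Br)cc12 | intermediate (not isolated)
6 | 6,7-dibromo-4-methoxynaphthalen-1-ol | COc1ccc(O)c2cc(Br)c(Br)cc12 | intermediate
7 | 6,7-dibromo-1,4-dimethoxynaphthalene | COc1ccc(OC)c2cc(Br)c(Br)cc12 | intermediate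
8 | 3-methylcyclohex-2-en-1-one | CC1=CC(=O)CCC1 | starting material
9 | 2,2,2-trifluoroethyl formate | O=COCC(F)(F)F | starting material
10 | (3-bromo-5,8-dimethoxynaphthalen-2-yl)lithium | [Li]c1cc2c(OC)ccc(OC)c2cc1Br | intermediate (not isolated)
11 | (3-bromo-5,8-dimethoxynaphthalen-2-yl)dimethylaluminium | C[Al](C)c1cc2c(OC)ccc(OC)c2cc1Br | intermediate (not isolated)
12 | dimethylaluminium (R)-3-(3-bromo-5,8-dimethoxynaphthalen-2-yl)-3-methylcyclohex-1-en-1-olate | C[Al](C)OC1=C[C@](C)(c2cc3c(OC)ccc(OC)c3cc2Br)CCC1 | intermediate (not isolated)
13 | lithium trimethylaluminate of the (R)-enolate of 12 | [Li+].C[Al-](C)(C)OC1=C[C@](C)(c2cc3c(OC)ccc(OC)c3cc2Br)CCC1 | intermediate (not isolated)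
14 | (R,Z)-3-(3-bromo-5,8-dimethoxynaphthalen-2-yl)-2-(hydroxymethylene)-3-methylcyclohexan-1-one (chelated enol form) | O=C1CCC[C@@](C)(c2cc3c(OC)ccc(OC)c3cc2Br)/C1=C/O | intermediate
15 | (S)-keto enol lactone: cyclohexanone ring A fused to the seven-membered enol lactone ring B (Ar–C(=O)–O–CH=C), which is fused to C6/C7 of a 1,4-dimethoxynaphthalene; quaternary C(Me) bonded to the naphthalene | O=C1CCC[C@]2(C)C1=COC(=O)c1cc3c(OC)ccc(OC)c3cc12 | intermediate
16 | potassium dienolate of 15 (enolate towards the ring CH2) | [K+].[O-]C1=CCC[C@]2(C)C1=COC(=O)c1cc3c(OC)ccc(OC)c3cc12 | intermediate (not isolated)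
17 | (S)-dienyl triflate: enol triflate of the ring A ketone of 15 | FC(F)(F)S(=O)(=O)OC1=CCC[C@]2(C)C1=COC(=O)c1cc3c(OC)ccc(OC)c3cc12 | intermediate
18 | (S)-dimethoxy diene lactone: 17 with methyl in place of the triflate group | CC1=CCC[C@]2(C)C1=COC(=O)c1cc3c(OC)ccc(OC)c3cc12 | intermediate
19 | (S)-naphthoquinone lactone: 18 with ring D as 1,4-quinone | CC1=CCC[C@]2(C)C1=COC(=O)c1cc3c(cc12)C(=O)C=CC3=O | intermediate
20 | hypotaurine (2-aminoethanesulfinic acid) | NCCS(=O)O | starting material
21 | (S)-sulfonylhydroquinone: 2-aminoethylsulfonyl group on the ring D carbon next to the C–OH that is para to the quaternary-carbon-bearing position of ring C | CC1=CCC[C@]2(C)C1=COC(=O)c1cc3c(cc12)c(O)cc(S(=O)(=O)CCN)c3O | intermediate (not isolated)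
22 | (S)-sulfonylquinone: quinone form of 21 | CC1=CCC[C@]2(C)C1=COC(=O)c1cc3c(cc12)C(=O)C=C(C3=O)S(=O)(=O)CCN | intermediate (not isolated)
23 | (S)-thiazine-fused hydroquinone: ring E closed, ring D as hydroquinone | CC1=CCC[C@]2(C)C1=COC(=O)c1cc3c(cc12)c(O)c1NCCS(=O)(=O)c1c3O | intermediate (not isolated)
24 | target compound, (S)-configured at the quaternary carbon | CC1=CCC[C@]2(C)C1=COC(=O)c1cc3c(cc12)C(=O)C1=C(C3=O)S(=O)(=O)CCN1 | target

**Step count and risks**

Total step count: 8. Longest linear sequence: 8 steps (1 → 24).

Steps most likely to fail:

1. Step 3. What may go wrong: sluggish or weakly face-selective transfer of the ortho-bromo naphthyl group to the β,β-disubstituted enone, loss of LiBr from aryllithium 10 before transmetallation, or incomplete C-formylation of the hindered enolate. Fallback: the roles of the two β-substituents are exchanged. Setting out from 7, bromine–lithium exchange (n-BuLi, –100 °C) and 1,2-addition to 3-ethoxycyclohex-2-en-1-one give the tertiary carbinol 1-(3-bromo-5,8-dimethoxynaphthalen-2-yl)-3-ethoxycyclohex-2-en-1-ol F1. On aqueous HCl work-up this should transpose to 3-(3-bromo-5,8-dimethoxynaphthalen-2-yl)cyclohex-2-en-1-one F2. Copper-catalysed asymmetric conjugate addition of Me3Al to F2 (copper thiophene-2-carboxylate Cu(O2CC4H3S), chiral phosphoramidite ligand, Et2O, –30 °C; ligand enantiomer chosen to give the (R)-enolate) then forms the quaternary centre with the small methyl nucleophile. It delivers the same aluminium enolate 12, at which the route is rejoined (MeLi, then 9, to 14).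

2. Step 4. What may go wrong: capture of the acylpalladium intermediate at carbon instead of at the enol oxygen (five-membered C-acylation), or direct C–O coupling without CO insertion. Fallback: the carboxyl group is made while the enol is masked, and ring B is closed by a separate O-acylation. Setting out from 14, O-alkylation (2-iodopropane, K2CO3, acetone) gives (R)-3-(3-bromo-5,8-dimethoxynaphthalen-2-yl)-3-methyl-2-[(propan-2-yloxy)methylidene]cyclohexan-1-one F3. Palladium-catalysed hydroxycarbonylation of the aryl bromide under anhydrous conditions (HCO2Li, Ac2O, iPr2NEt, LiCl, Pd2(dba)3, DMF, 80 °C) gives 3-[(1S)-1-methyl-3-oxo-2-[(propan-2-yloxy)methylidene]cyclohexyl]-5,8-dimethoxynaphthalene-2-carboxylic acid F4. Dilute aqueous HCl in THF releases 3-[(1S)-2-(hydroxymethylidene)-1-methyl-3-oxocyclohexyl]-5,8-dimethoxynaphthalene-2-carboxylic acid F5. Carbodiimide-mediated O-acylation of the enol (EDC, CH2Cl2, no DMAP) closes ring B and comes back to the route at 15.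

3. Step 8. What may go wrong: low or reversed site selectivity of the sulfinate addition between the two quinone CH carbons, or aminolysis of the enol lactone by the free amine. Fallback: if the first nucleophile proves to prefer the other quinone CH, the order of bond formation is inverted so that nitrogen enters first at that carbon. Setting out from 19, oxidative amination with 2-(tritylsulfanyl)ethan-1-amine (EtOH, air, rt) gives the (S)-2-{[2-(tritylsulfanyl)ethyl]amino}quinone F6. Detritylation (TFA, Et3SiH, CH2Cl2) frees the thiol, which closes the ring by conjugate addition and air oxidation to the (S)-dihydrothiazine (sulfide) quinone F7. Chemoselective S-oxidation (H2O2, Na2WO4 cat., MeOH, 0 °C) gives the sulfone and comes back to the route at 24.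

**Further compounds**

F1 | step 3 | 1-(3-bromo-5,8-dimethoxynaphthalen-2-yl)-3-ethoxycyclohex-2-en-1-ol (racemic) | CCOC1=CC(O)(CCC1)c1cc2c(OC)ccc(OC)c2cc1Br
F2 | step 3 | 3-(3-bromo-5,8-dimethoxynaphthalen-2-yl)cyclohex-2-en-1-one | O=C1C=C(CCC1)c1cc2c(OC)ccc(OC)c2cc1Br
F3 | step 4 | (R)-3-(3-bromo-5,8-dimethoxynaphthalen-2-yl)-3-methyl-2-[(propan-2-yloxy)methylidene]cyclohexan-1-one | CC(C)OC=C1C(=O)CCC[C@@]1(C)c1cc2c(OC)ccc(OC)c2cc1Br
F4 | step 4 | 3-[(1S)-1-methyl-3-oxo-2-[(propan-2-yloxy)methylidene]cyclohexyl]-5,8-dimethoxynaphthalene-2-carboxylic acid | CC(C)OC=C1C(=O)CCC[C@@]1(C)c1cc2c(OC)ccc(OC)c2cc1C(=O)O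
F5 | step 4 | 3-[(1S)-2-(hydroxymethylidene)-1-methyl-3-oxocyclohexyl]-5,8-dimethoxynaphthalene-2-carboxylic acid | O=C1CCC[C@@](C)(c2cc3c(OC)ccc(OC)c3cc2C(=O)O)C1=CO
F6 | step 8 | (S)-aminoquinone: 19 bearing a 2-(tritylsulfanyl)ethylamino group on the quinone carbon next to the carbonyl that is para to the lactone carbonyl position of ring C | CC1=CCC[C@]2(C)C1=COC(=O)c1cc3c(cc12)C(=O)C(NCCSC(c1ccccc1)(c1ccccc1)c1ccccc1)=CC3=O
F7 | step 8 | (S)-dihydrothiazine quinone: the target with sulfide in place of the sulfone | CC1=CCC[C@]2(C)C1=COC(=O)c1cc3c(cc12)C(=O)C1=C(C3=O)SCCN1
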